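I decide to read this flask by one clock, and then to ask how the charge of D moves it.

| setting | noon | flask |
|---|---|---|
| J | 0.58 M | 0.58 M |
| D | 0.2 mol% | 0.2 mol% |
| remark | the very flask that is asked about, followed so far |  |

- noon (time / h: E / %, J / %): 0.833: 13, 89; 2.00: 25, 78; 4.00: 33, 64; 6.00: 47, 57

(standard deviation of a reading: 1.5 percentage points)

- factor on the rate of making E when 50% of the J are converted if D is charged twice over
- factor on the rate when 50% of the J are converted if D is charged at 0.04 mol% instead

- the numbers in the tables scatter with a standard deviation of 1.5 percentage points
- no earlier run changes the charge of D; that part of a forecast is a guess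

The J readings of the noon run sit near a second-order decay, so I let the charged [J] over the present [J], less one, grow in proportion to time. At 6.00 h in that run this quantity reads 0.754, and on a straight line it reaches one at my clock, my estimate of the half-conversion time, by which half of the J is gone: 7.95 h, a reading that carries the scatter of one point.

Next I suppose that the rate at a given conversion follows the charge of D, so the clock shrinks as the charge grows. Doubling D then gives 3.98 h, and 0.04 mol% gives 39.8 h. So I commit to factors of 2 and 0.200.

The weak link is the supposition that an equal share of D works at equal conversion, since by my reckoning these flasks arrive there at very different times. A loss of D over hours costs the long clock more than the short one, and from the noon readings I can't tell such a loss from a true second order. So if my factors are off, I expect the first to lie above 2 and the second below 0.200.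

The forecast gives 2.1 (from 1.4 to 3.3) and 0.19 (from 0.05 to 0.4), close to my numbers, and reasons of a deactivation over time that “a slow run reaches 50 % late with less live catalyst”.

The simulation gives 2.59 for doubled D, above the forecast, and 0.191 at 0.04 mol%, which agrees with it.

    J + D ⇌ X (K = 0.630 M⁻¹, k = 1400 M⁻¹ h⁻¹)
    Z → D + E (k = 23000 h⁻¹)
    D ⇌ G (K = 1.70, k = 0.360 h⁻¹)
    X ⇌ Z (K = 8.40, k = 320 h⁻¹)
    2 Z → Q (k = 140 M⁻¹ h⁻¹)

Taken alone, the pair D and G relaxes in 1.75 h, the reciprocal of the sum of its forward and back constants, which is shorter than my clock of 7.95 h for this flask; my estimated clock of 3.98 h for doubled D is 2.27 times that relaxation, and my estimated 39.8 h at 0.04 mol% is 22.7 times it. At 50% conversion, G holds 57.4% of the catalyst in this flask and 59.3% in the flask charged with 0.04 mol%.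

(The data were generated by integration for substances that don't exist; noise was put on by code.)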